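The numbers in the tables were computed with made-up constants.

Start at early times. The amber run holds 16.2% target at 15.0 min, then flattens: 29.9% at 80.0 min, 29.9% at 120 min. The violet run flattens too, near 25.6%. Yet amber still holds 69.7% starting material. Target and starting material add up to 99.6% there, so take starting material as what target leaves.

| flask | starting material | second substrate | reagent | free catalyst | remark | time |
|---|---|---|---|---|---|---|
| amber | 0.010 M | 6.7 mM | 9 mM | 50 µM | run made earlier |  |
| violet | 0.010 M | 15 mM | 9 mM | 50 µM | run made earlier |  |
| flask | 0.010 M | 10.0 mM | 9.00 mM | 50 µM |  | 2.5 h |

- amber (time / min: target / %, starting material / %): 15.0: 16.2, 83.0; 40.0: 26.0, 74.2; 80.0: 29.9, 70.1; 120: 29.9, 69.7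
- violet (time / min: target / %, starting material / %): 30.0: 18.9, 81.2; 60.0: 23.2, 76.6; 90.0: 24.3, 74.6; 120: 25.6, 75.2

(standard deviation of a reading: 0.3 percentage points)

- amount of target in the flask at 2.5 h, in percent of the starting material charged
- amount of starting material in the flask at 2.5 h, in percent of the starting material charged

Look at the charges. In the flask, reagent stands below starting material and below second substrate. So treat it as the limiting reagent, the charge expected to run out first. Take one reagent per target and write its balance:

reagent charged = reagent in target + reagent lost elsewhere

The lost part is unseen, so read the first term. Define the reagent share: target formed on the plateau per reagent charged.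

amber: 29.9% × 0.010 M / 9 mM = 33.2%

violet: 25.6% × 0.010 M / 9 mM = 28.4%

Both are readings and carry their scatter. The violet run, with more second substrate, shows the lower share. Place the flask on a straight line between them, by second substrate:

flask: 33.2% + (28.4% − 33.2%) × (10.0 mM − 6.7 mM) / (15 mM − 6.7 mM) = 31.3%

So I put the flask's reagent share at 31.3%, target formed per reagent charged. Amber reads flat from 80.0 min, so I take the flask at 2.5 h as on its plateau.

target: 31.3% × 9.00 mM / 0.010 M = 28.2%

starting material: the rest, 71.8%

The forecast gives 28.5% target and 71.5% starting material, noting that “more second substrate lowers the rate”. Its target stands 0.30 percentage points above my figure.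

The flask gives 28.3% target and 71.5% starting material.

    starting material + free catalyst ⇌ catalyst intermediate A (K = 250 M⁻¹, k = 1050 M⁻¹ min⁻¹)
    catalyst intermediate B → spent catalyst (k = 0.0118 min⁻¹)
    reagent + catalyst intermediate A → free catalyst + target (k = 1150 M⁻¹ min⁻¹)
    second substrate + free catalyst ⇌ catalyst intermediate B (K = 78.0 M⁻¹, k = 1000 M⁻¹ min⁻¹)
    2 reagent → homo dimer (k = 5.93 M⁻¹ min⁻¹)
    reagent + catalyst intermediate B → free catalyst + second product (k = 790 M⁻¹ min⁻¹)

The flask's reagent share comes to 31.4%, and its reagent is down to 0.25% of its charge, less than the 71% of its charge of starting material left. With these charges of reagent and starting material, the forecast's target stands or falls with the share. The neighbour flask moves it: charge 2.0 × 10⁻⁴ M of free catalyst instead of 50 µM and read at 2.5 h. Its reagent stands at 0%. Its target is 45.4%, so its share is 50.4%. Homo dimer there holds 29.0% of the reagent charged, against 57.0% in the flask. The neighbour flask's starting material stands at 54.0%.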